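**Retrosynthetic overview**
- The target is the hepta-O-benzyl ether after hydrogenolysis; every C-2/C-3 pair comes from one chiral C3 unit, a (2R,3S)-3-aryl-oxirane-2-carbaldehyde.
- Each pyran ring is built by [3+3] annulation of a phenol ring with that epoxy-aldehyde (C-4–C-4a by ortho-hydroxyalkylation, then O-1–C-2 by 6-endo epoxide opening), not by joining preformed flavans.
- Interflavan bonds: upper C-4–aryl by syn opening of a 3,4-epoxyflavan with resorcinol borate (4β); middle C-4–aryl by SN1 condensation of the middle 3,4-diol with resorcinol (4α). Each new resorcinol ring is then annulated.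
- Key step: 3-benzyloxyphenol plus the epoxy-aldehyde gives the upper 3,4-epoxyflavan in one flask (pyran and oxirane rings, three stereocentres).
- Ring order: upper C-ring with its oxirane, then middle C-ring, then lower C-ring (formed directly as the terminal 3,4-diol).

Assumption: the SMILES is read as fisetinidol-(4β→6)-fisetinidol-(4α→6)-(+)-mollisacacidin, i.e. upper unit 2R,3S,4S (3,4-cis), middle unit 2R,3S,4R (3,4-trans), lower unit 2R,3S,4R (3,4-trans diol).

**Route**

Step 1
Reactants: 1 3,4-bis(benzyloxy)benzaldehyde; 2 (triphenylphosphoranylidene)acetaldehyde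
Product: 3 (E)-3-[3,4-bis(benzyloxy)phenyl]prop-2-enal
Conditions: toluene, 80 °C
Reagents that add atoms: none
Why: Wittig olefination with the stabilised formylmethylene ylide gives the (E)-enal selectively from the non-enolisable aldehyde.

Step 2
Reactants: 3 (E)-3-[3,4-bis(benzyloxy)phenyl]prop-2-enal
Product: 4 (2R,3S)-3-[3,4-bis(benzyloxy)phenyl]oxirane-2-carbaldehyde
Conditions: 35% aq. H2O2, (R)-2-{bis[3,5-bis(trifluoromethyl)phenyl][(trimethylsilyl)oxy]methyl}pyrrolidine (10 mol %), CH2Cl2, rt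
Reagents that add atoms: hydrogen peroxide, OO
Why: Jørgensen iminium/enamine organocatalytic epoxidation, in which the (R)-diarylprolinol silyl ether shields one face of the iminium ion so that hydroperoxide adds to Cβ and the enamine closes the trans-oxirane, sets the (2R,3S) configuration that later becomes C-3 (retained) and C-2 (after inversion) of every flavan unit.

Step 3
Reactants: 5 3-(benzyloxy)phenol; 4 (2R,3S)-3-[3,4-bis(benzyloxy)phenyl]oxirane-2-carbaldehyde
Product: 7 (2R,3S,4S)-7-(benzyloxy)-2-[3,4-bis(benzyloxy)phenyl]-3,4-epoxychromane, via flavan-3,4-diol 6 (not isolated)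
Conditions: (i) EtMgBr (1.0 equiv), Et2O then toluene, 0 °C; 4, −20 °C → rt; (ii) PPh3, DIAD, THF, 0 °C → rt, same flask; filtration through basic alumina, used at once
Reagents that add atoms: none
Why: Proposed new method: Casiraghi-type ortho-hydroxyalkylation of the bromomagnesium phenoxide (C–C bond para to OBn) is followed by Mg-assisted 6-endo phenolysis of the aryl oxirane with inversion at the benzylic carbon (2,3-trans, C-3 oxygen retained) to give diol 6, and Mitsunobu-type cyclodehydration then breaks only the electron-rich benzylic C-4–O bond so that O-3 closes the oxirane on the face anti to the 2-aryl group, the closest known reactions being ortho-specific hydroxyalkylation of magnesium phenoxides, 6-endo epoxide cyclisations to flavan-3-ols and Mitsunobu epoxide formation from 1-aryl-1,2-diols.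

Step 4
Reactants: 7 (2R,3S,4S)-7-(benzyloxy)-2-[3,4-bis(benzyloxy)phenyl]-3,4-epoxychromane; 8 resorcinol
Product: 9 (2R,3S,4S)-7-(benzyloxy)-2-[3,4-bis(benzyloxy)phenyl]-4-(2,4-dihydroxyphenyl)chroman-3-ol
Conditions: 8 (3 equiv), BH3·SMe2 (1 equiv), THF, rt; then 7, toluene–THF, −78 °C → rt; aq. NaHCO3
Reagents that add atoms: none
Why: Proposed new method: boron of the resorcinol borate activates the benzylic oxirane and, within the resulting ion pair, the boron-bound aryloxy group delivers its less hindered ortho carbon (para to the second OH) to C-4 on the face of the departing oxygen, giving the 3,4-cis (4β, 4S) aryl group with retention, the closest known reactions being the syn-stereoselective ring opening of benzylic epoxides by aryl borates and its ortho-selective Friedel–Crafts variant.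

Step 5
Reactants: 9 (2R,3S,4S)-7-(benzyloxy)-2-[3,4-bis(benzyloxy)phenyl]-4-(2,4-dihydroxyphenyl)chroman-3-ol; 4 (2R,3S)-3-[3,4-bis(benzyloxy)phenyl]oxirane-2-carbaldehyde
Product: 10 (2R,3S,4R)-6-{(2R,3S,4S)-7-(benzyloxy)-2-[3,4-bis(benzyloxy)phenyl]-3-hydroxychroman-4-yl}-2-[3,4-bis(benzyloxy)phenyl]chromane-3,4,7-triol
Conditions: EtMgBr (3.1 equiv), toluene–THF, 0 °C; 4 (1.2 equiv), −20 °C → rt
Reagents that add atoms: none
Why: Proposed new method: the same magnesium-phenoxide ortho-hydroxyalkylation/6-endo epoxide phenolysis as in step 3 (stage i), here at the resorcinol carbon ortho to one OMg and para to the other with ring closure through the adjacent oxygen, builds the middle pyran ring with 2R,3S fixed by 4, and the C-4 carbinol configuration is irrelevant because it is ionised in step 6.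

Step 6
Reactants: 10 (2R,3S,4R)-6-{(2R,3S,4S)-7-(benzyloxy)-2-[3,4-bis(benzyloxy)phenyl]-3-hydroxychroman-4-yl}-2-[3,4-bis(benzyloxy)phenyl]chromane-3,4,7-triol; 8 resorcinol
Product: 11 (2R,3S,4R)-6-{(2R,3S,4S)-7-(benzyloxy)-2-[3,4-bis(benzyloxy)phenyl]-3-hydroxychroman-4-yl}-2-[3,4-bis(benzyloxy)phenyl]-4-(2,4-dihydroxyphenyl)chromane-3,7-diol
Conditions: 8 (10 equiv), 0.1 M HCl, EtOH–THF–H2O, rt
Reagents that add atoms: none
Why: Acid-catalysed SN1 Friedel–Crafts condensation of a 7-hydroxyflavan-3,4-diol with resorcinol (the classical leucofisetinidin coupling), in which the para-hydroxy-stabilised C-4 cation is attacked anti to the 3-OH to give mainly the 3,4-trans (4α, 4R) adduct (expected about 2–3:1, the 3,4-cis epimer being removed by chromatography).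

Step 7
Reactants: 11 (2R,3S,4R)-6-{(2R,3S,4S)-7-(benzyloxy)-2-[3,4-bis(benzyloxy)phenyl]-3-hydroxychroman-4-yl}-2-[3,4-bis(benzyloxy)phenyl]-4-(2,4-dihydroxyphenyl)chromane-3,7-diol; 4 (2R,3S)-3-[3,4-bis(benzyloxy)phenyl]oxirane-2-carbaldehyde
Product: 12 hepta-O-benzyl ether of the target (7-O-benzyl on the upper unit and 3',4'-di-O-benzyl on all three units; 2R,3S,4S / 2R,3S,4R / 2R,3S,4R)
Conditions: EtMgBr (5.1 equiv), toluene–THF, 0 °C; 4 (1.2 equiv), −20 °C → rt
Reagents that add atoms: none
Why: Proposed new method: third use of the magnesium-phenoxide ortho-hydroxyalkylation/6-endo epoxide phenolysis, now on the free resorcinol ring, in which Cram-chelate addition of the aryl carbon to the Mg-bound epoxy-aldehyde sets C-4 as R (3,4-trans) while 4 fixes 2R,3S, so the terminal flavan-3,4-diol is formed directly.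

Step 8
Reactants: 12 hepta-O-benzyl ether of the target
Product: 13 fisetinidol-(4β→6)-fisetinidol-(4α→6)-(+)-mollisacacidin (CNP0255184.1)
Conditions: H2 (1 atm), 10% Pd/C, THF–MeOH, rt, stopped at full debenzylation
Reagents that add atoms: none
Why: Catalytic hydrogenolysis of the seven aryl benzyl ethers under neutral conditions leaves the interflavan bonds and the more slowly cleaved benzylic 4-OH intact and creates no new stereocentre.

**Compound list**

1 | 3,4-bis(benzyloxy)benzaldehyde | O=Cc1ccc(OCc2ccccc2)c(OCc2ccccc2)c1 | starting material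
2 | (triphenylphosphoranylidene)acetaldehyde | O=CC=P(c1ccccc1)(c1ccccc1)c1ccccc1 | starting material
3 | (E)-3-[3,4-bis(benzyloxy)phenyl]prop-2-enal | O=C/C=C/c1ccc(OCc2ccccc2)c(OCc2ccccc2)c1 | intermediate
4 | (2R,3S)-3-[3,4-bis(benzyloxy)phenyl]oxirane-2-carbaldehyde (trans) | O=C[C@@H]1O[C@H]1c1ccc(OCc2ccccc2)c(OCc2ccccc2)c1 | intermediate
5 | 3-(benzyloxy)phenol | Oc1cccc(OCc2ccccc2)c1 | starting material
6 | (2R,3S,4R)-7-(benzyloxy)-2-[3,4-bis(benzyloxy)phenyl]chromane-3,4-diol (present in the flask as its magnesium alkoxide) | c1ccccc1COc1ccc2c(c1)O[C@H](c1ccc(OCc3ccccc3)c(OCc3ccccc3)c1)[C@@H](O)[C@@H]2O | intermediate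
7 | (2R,3S,4S)-7-(benzyloxy)-2-[3,4-bis(benzyloxy)phenyl]-3,4-epoxychromane (oxirane anti to the 2-aryl group) | c1ccccc1COc1ccc2c(c1)O[C@H](c1ccc(OCc3ccccc3)c(OCc3ccccc3)c1)[C@H]3O[C@@H]23 | intermediate
8 | resorcinol (benzene-1,3-diol) | Oc1cccc(O)c1 | starting material
9 | (2R,3S,4S)-7-(benzyloxy)-2-[3,4-bis(benzyloxy)phenyl]-4-(2,4-dihydroxyphenyl)chroman-3-ol (2,3-trans-3,4-cis) | c1ccccc1COc1ccc2c(c1)O[C@H](c1ccc(OCc3ccccc3)c(OCc3ccccc3)c1)[C@@H](O)[C@H]2c1ccc(O)cc1O | intermediate
10 | (2R,3S,4R)-6-{(2R,3S,4S)-7-(benzyloxy)-2-[3,4-bis(benzyloxy)phenyl]-3-hydroxychroman-4-yl}-2-[3,4-bis(benzyloxy)phenyl]chromane-3,4,7-triol | c1ccccc1COc1ccc2c(c1)O[C@H](c1ccc(OCc3ccccc3)c(OCc3ccccc3)c1)[C@@H](O)[C@H]2c1cc2c(cc1O)O[C@H](c1ccc(OCc3ccccc3)c(OCc3ccccc3)c1)[C@@H](O)[C@@H]2O | intermediate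
11 | (2R,3S,4R)-6-{(2R,3S,4S)-7-(benzyloxy)-2-[3,4-bis(benzyloxy)phenyl]-3-hydroxychroman-4-yl}-2-[3,4-bis(benzyloxy)phenyl]-4-(2,4-dihydroxyphenyl)chromane-3,7-diol | c1ccccc1COc1ccc2c(c1)O[C@H](c1ccc(OCc3ccccc3)c(OCc3ccccc3)c1)[C@@H](O)[C@H]2c1cc2c(cc1O)O[C@H](c1ccc(OCc3ccccc3)c(OCc3ccccc3)c1)[C@@H](O)[C@@H]2c1ccc(O)cc1O | intermediate
12 | hepta-O-benzyl ether of the target: 7-O-benzyl-3',4'-di-O-benzylfisetinidol-(4β→6)-3',4'-di-O-benzylfisetinidol-(4α→6)-3',4'-di-O-benzylmollisacacidin | c1ccccc1COc1ccc2c(c1)O[C@H](c1ccc(OCc3ccccc3)c(OCc3ccccc3)c1)[C@@H](O)[C@H]2c1cc2c(cc1O)O[C@H](c1ccc(OCc3ccccc3)c(OCc3ccccc3)c1)[C@@H](O)[C@@H]2c1cc2c(cc1O)O[C@H](c1ccc(OCc3ccccc3)c(OCc3ccccc3)c1)[C@@H](O)[C@@H]2O | intermediate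
13 | fisetinidol-(4β→6)-fisetinidol-(4α→6)-(+)-mollisacacidin (upper 2R,3S,4S; middle 2R,3S,4R; lower 2R,3S,4R) | Oc1ccc2c(c1)O[C@H](c1ccc(O)c(O)c1)[C@@H](O)[C@H]2c1cc2c(cc1O)O[C@H](c1ccc(O)c(O)c1)[C@@H](O)[C@@H]2c1cc2c(cc1O)O[C@H](c1ccc(O)c(O)c1)[C@@H](O)[C@@H]2O | target

**Step count and risks**

Total steps: 8. Longest linear sequence: 8 (1 → 3 → 4 → 7 → 9 → 10 → 11 → 12 → 13; compound 4 is used three times).

The three steps most likely to fail:

The one-flask annulation and oxirane closure (step 3) is the least certain. The electron-rich aryl oxirane of 4 may rearrange under magnesium Lewis acidity, a 5-exo closure may compete, and 7 is acid-labile. The fallback sets out from 5 and uses the enal 3 instead of 4. Phenylboronic acid/acetic acid-mediated [3+3] condensation (toluene, reflux, Dean–Stark) gives racemic 7-(benzyloxy)-2-[3,4-bis(benzyloxy)phenyl]-2H-chromene F1. Jacobsen epoxidation with the (S,S)-(salen)Mn(III) catalyst (NaOCl, 4-phenylpyridine N-oxide, CH2Cl2, 0 °C) then serves as a kinetic resolution: the (2S)-chromene is oxidised on the face anti to its aryl group. This returns to the route at 7, at the cost of at most 50% yield.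

The syn arylation (step 4) may give the cis aryl ether by O-delivery, or attack through the resorcinol carbon between the two hydroxyls. The fallback sets out from 7 with 8 under non-directed SN1 conditions (BF3·OEt2 cat., THF, −78 °C, excess 8). It gives the 3,4-trans epimer (2R,3S,4R)-7-(benzyloxy)-2-[3,4-bis(benzyloxy)phenyl]-4-(2,4-dihydroxyphenyl)chroman-3-ol F2 as the major product and 9 as the minor one (expected about 2–3:1). Compound 9 is separated by chromatography and the route is rejoined at 9.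

The last annulation (step 7) is run on a pentahydroxy substrate: hydroxyalkylation may also occur at C-8 of the middle unit, and the C-4 selectivity depends on chelation. The fallback sets out from 10 and bypasses 11. The lower unit is made separately from 8 and 4 with EtMgBr (as in step 5), giving (2R,3S,4R)-2-[3,4-bis(benzyloxy)phenyl]chromane-3,4,7-triol F3. Compound 10 is then condensed with excess F3 (5 equiv, 0.1 M HCl, THF–EtOH, rt), C-6 of F3 attacking the C-4 cation of the middle unit anti to its 3-OH. Self-condensation products of F3 are removed on Sephadex LH-20, and the route is rejoined at 12.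

Further compounds
F1 | step 3 | (±)-7-(benzyloxy)-2-[3,4-bis(benzyloxy)phenyl]-2H-chromene (racemate) | c1ccccc1COc1ccc2C=CC(c3ccc(OCc4ccccc4)c(OCc4ccccc4)c3)Oc2c1
F2 | step 4 | (2R,3S,4R)-7-(benzyloxy)-2-[3,4-bis(benzyloxy)phenyl]-4-(2,4-dihydroxyphenyl)chroman-3-ol | c1ccccc1COc1ccc2c(c1)O[C@H](c1ccc(OCc3ccccc3)c(OCc3ccccc3)c1)[C@@H](O)[C@@H]2c1ccc(O)cc1O
F3 | step 7 | (2R,3S,4R)-2-[3,4-bis(benzyloxy)phenyl]chromane-3,4,7-triol | Oc1ccc2c(c1)O[C@H](c1ccc(OCc3ccccc3)c(OCc3ccccc3)c1)[C@@H](O)[C@@H]2O
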